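The cyclohexane ring (C6–C11, iridal numbering) is closed last, between its two contiguous fully substituted carbons: the carbinol carbon C10 and the quaternary carbon C11. In the acyclic precursor both are electrophiles: C10 is a methyl ketone and C11 the β-carbon of an (E)-vinyl sulfone. A samarium diiodide ketyl–olefin cyclisation joins them with polarity reversal (6-exo). In one operation it creates the ring, the tertiary alcohol and the quaternary centre, with the C10 hydroxyl trans to C12, under control of the C6 stereocentre. The sulfonyl group that activates C11 then carries the C13–C23 side chain onto C12 and is removed reductively.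

Key step: step 6

Remark: atoms carry iridal numbers throughout: C1 (CHO), C2, C3 (CH2OH), C4, C5, ring C6 (CH)–C7 (alkylidene carbon)–C8–C9–C10 (C(OH)CH3)–C11 (quaternary), side chain C12–C23 with the carbinol at C16. Silyl ether 1, hydrazone 14 and ylide 17 are taken as purchasable.

**Ring fragment**

Step 1
Reactants: 1 tert-butyl(but-3-yn-1-yloxy)dimethylsilane; 2 2-bromopropene
Product: 4 (E)-tert-butyldimethyl[(5-methylhexa-3,5-dien-1-yl)oxy]silane, via alkenylzirconocene chloride 3 (not isolated)
Conditions: Cp2Zr(H)Cl, THF, rt; then 2, Pd(PPh3)4 (5 mol%), ZnCl2 (20 mol%), THF, rt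
Reagents that add atoms: none
Why: Hydrozirconation adds Zr–H syn and anti-Markovnikov to the terminal alkyne and the Negishi cross-coupling proceeds with retention, so the (E)-diene should form with the silyl ether untouched.

Step 2
Reactants: 4 (E)-diene
Product: 5 (Z)-tert-butyldimethyl{[5-methyl-6-(4,4,5,5-tetramethyl-1,3,2-dioxaborolan-2-yl)hex-4-en-1-yl]oxy}silane
Conditions: pinacolborane, Ni(cod)2 (2.5 mol%), PCy3 (2.5 mol%), toluene, rt
Reagents that add atoms: pinacolborane, CC1(C)OBOC1(C)C
Why: Nickel-catalysed 1,4-hydroboration of the s-cis diene through a π-allylnickel hydride should place boron on the unsubstituted terminus C12 and hydrogen on C5, which fixes the (Z)-geometry of the trisubstituted allylboronate.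

Step 3
Reactants: 5 (Z)-allylboronate; 6 pent-4-enal
Product: 8 (3S,4S)-3-[3-(tert-butyldimethylsilyloxy)propyl]-2-methylocta-1,7-dien-4-ol, via pinacol borate ester 7 (not isolated)
Conditions: (R)-3,3′-bis(2,4,6-triisopropylphenyl)-1,1′-binaphthyl-2,2′-diyl hydrogen phosphate ((R)-TRIP, 5 mol%), 4 Å MS, toluene, −30 → 0 °C; aq. NaHCO3 work-up
Reagents that add atoms: none
Why: Chiral phosphoric acid-catalysed allylboration through a closed chair (Zimmerman–Traxler) transition state, in which the (Z)-geometry of 5 translates into the syn relationship of the C7 hydroxyl and the C6 side chain; (R)-TRIP is expected to select the aldehyde face that gives the (4S)-carbinol, and the antipodal acid would give the mirror image.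

Step 4
Reactants: 8 dienol
Product: 9 (5S,6S)-5-hydroxy-7-methyl-6-[3-(tert-butyldimethylsilyloxy)propyl]oct-7-en-2-one
Conditions: PdCl2 (10 mol%), CuCl (1 equiv), O2 (1 atm), DMF/H2O 7:1, rt
Reagents that add atoms: water, O
Why: Tsuji–Wacker oxidation by Markovnikov hydroxypalladation of the monosubstituted alkene should give the methyl ketone, while the 1,1-disubstituted isopropenyl group is inert and any cyclic hemiketal formed with the C7 hydroxyl is in equilibrium with the γ-hydroxy ketone.

Step 5
Reactants: 9 isopropenyl hydroxy ketone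
Product: 11 (5S,6S,7E)-5-hydroxy-7-methyl-8-(phenylsulfonyl)-6-[3-(tert-butyldimethylsilyloxy)propyl]oct-7-en-2-one, via β-iodo sulfone 10 (not isolated)
Conditions: PhSO2Na (2 equiv), I2 (1.5 equiv), EtOAc/H2O, visible light, rt; Na2S2O3 wash; then Et3N (3 equiv), CH2Cl2, 0 °C
Reagents that add atoms: sodium benzenesulfinate, [Na+].[O-]S(=O)c1ccccc1
Why: Benzenesulfonyl iodide generated in the flask adds by a radical chain (sulfonyl radical to the CH2 terminus, iodine-atom transfer to the tertiary radical), and triethylamine then removes the acidic α-sulfonyl proton in an anti elimination of HI, which should give the conjugated (E)-vinyl sulfone without touching C6.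

Step 6
Reactants: 11 keto vinyl sulfone
Product: 12 (1S,2S,3S,4S)-1,2-dimethyl-2-[(phenylsulfonyl)methyl]-3-[3-(tert-butyldimethylsilyloxy)propyl]cyclohexane-1,4-diol
Conditions: SmI2 (2.5 equiv, 0.1 M in THF), HMPA (8 equiv), t-BuOH (3 equiv), THF, −78 → 0 °C
Reagents that add atoms: none
Why: Electron transfer from divalent samarium to the methyl ketone gives a ketyl radical anion at C10 that adds to C11, the β-carbon of the vinyl sulfone; the α-sulfonyl radical so formed is reduced by a second equivalent and protonated by tert-butanol, so two carbons that are both electrophilic are joined reductively. The closest known reaction type is the SmI2-mediated ketyl–olefin reductive cyclisation of unsaturated ketones onto acrylates and vinyl sulfones. The ring C6–C7–C8–C9–C10–C11 is closed in the 6-exo-trig mode. Both new stereocentres should come from one chair-like transition state in which the C6 side chain and the C7 oxygen (set in step 3) are equatorial, the bulky samarium-bound ketyl oxygen is pseudo-equatorial and the sulfonyl-bearing alkene terminus is equatorial and turned away from it, so the two methyl groups end trans-diaxial, the C10 hydroxyl trans to C12 and C12 trans to the C5 chain. The step needs reduction of the ketone in the presence of the vinyl sulfone and attack at C11 rather than C12: HMPA speeds ketyl formation, the sulfonyl group makes only C11 electrophilic (6-exo, not 7-endo), and the free C7 hydroxyl and the silyl ether are inert to SmI2.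

**Side-chain fragment**

Step 7
Reactants: 13 geranyl bromide; 14 acetaldehyde N,N-dimethylhydrazone
Product: 16 (4E)-5,9-dimethyldeca-4,8-dienal, via geranylated hydrazone 15 (not isolated)
Conditions: 14, LiN(i-Pr)2, THF, −78 → 0 °C; 13, −78 °C → rt; then aq. oxalic acid/Et2O, rt
Reagents that add atoms: water, O
Why: Azaenolate alkylation of the lithiated dimethylhydrazone by SN2 displacement of the primary allylic bromide should keep the (E)-alkene, and biphasic acid hydrolysis releases the non-conjugated aldehyde.

Step 8
Reactants: 16 dienal; 17 ethyl 2-(triphenylphosphoranylidene)propanoate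
Product: 19 ethyl (2E,4R,6E)-2,7,11-trimethyl-4-(phenylaminooxy)dodeca-2,6,10-trienoate, via α-anilinooxy aldehyde 18 (not isolated)
Conditions: 16 (1.2 equiv), PhNO (1.0 equiv, slow addition), L-proline (20 mol%), CHCl3, 0 °C; then 17 (1.5 equiv), 0 °C → rt
Reagents that add atoms: nitrosobenzene, O=Nc1ccccc1
Why: Proline enamine catalysis (α-aminoxylation), in which the carboxylic acid directs nitrosobenzene so that oxygen is delivered to one enamine face, should set C16 as (R) with L-proline, and the stabilised ylide traps the labile α-oxy aldehyde in situ in an (E)-selective Wittig reaction.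

Step 9
Reactants: 19 anilinooxy enoate
Product: 20 ethyl (2E,4R,6E)-4-hydroxy-2,7,11-trimethyldodeca-2,6,10-trienoate
Conditions: Zn dust, AcOH/THF, 0 °C → rt
Reagents that add atoms: none
Why: Zinc in acetic acid cleaves the weak N–O bond reductively while the enoate and the trisubstituted alkenes are inert.

Step 10
Reactants: 20 hydroxy enoate
Product: 21 ethyl (2E,4R,6E)-4-(tert-butyldimethylsilyloxy)-2,7,11-trimethyldodeca-2,6,10-trienoate
Conditions: TBSCl, imidazole, DMF, rt
Reagents that add atoms: tert-butyldimethylsilyl chloride, CC(C)(C)[Si](C)(C)Cl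
Why: Standard silylation of the secondary allylic alcohol with imidazole as base and nucleophilic catalyst.

Step 11
Reactants: 21 silyloxy enoate
Product: 22 (2E,4R,6E)-4-(tert-butyldimethylsilyloxy)-2,7,11-trimethyldodeca-2,6,10-trien-1-ol
Conditions: i-Bu2AlH (2.5 equiv), CH2Cl2, −78 °C; Rochelle salt work-up
Reagents that add atoms: none
Why: 1,2-Reduction of the conjugated ester by i-Bu2AlH at low temperature should give the allylic alcohol without touching the alkenes or the silyl ether.

Step 12
Reactants: 22 allylic alcohol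
Product: 23 (2E,4R,6E)-1-bromo-4-(tert-butyldimethylsilyloxy)-2,7,11-trimethyldodeca-2,6,10-triene
Conditions: CBr4, PPh3, 2,6-lutidine, CH2Cl2, 0 °C
Reagents that add atoms: carbon tetrabromide, BrC(Br)(Br)Br
Why: Appel reaction, in which bromide displaces the alkoxyphosphonium ion by SN2 at the primary allylic carbon, so the (E)-geometry and the C16 centre are untouched.

**Union and end game**

Step 13
Reactants: 12 sulfonyl diol; 23 allylic bromide
Product: 24 C12-alkylated sulfone (both C12 epimers)
Conditions: 12, n-BuLi (3.1 equiv), THF/DMPU 5:1, −78 °C; then 23 (1.2 equiv), −78 → −40 °C; aq. NH4Cl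
Reagents that add atoms: none
Why: Sulfone alkylation, in which both hydroxyls are first converted into lithium alkoxides and the third equivalent of base forms the α-sulfonyl carbanion at C12, by far the best nucleophile present, which displaces the primary allylic bromide by SN2; the new centre at C12 is of no consequence.

Step 14
Reactants: 24 alkylated sulfone
Product: 25 desulfonylated diol with the complete carbon chain C3–C23
Conditions: Na(Hg) (6% Na), Na2HPO4, MeOH/THF 3:1, −20 → 0 °C
Reagents that add atoms: none
Why: Reductive desulfonylation by electron transfer from sodium amalgam (C–S cleavage, protonation by methanol) in buffered medium should leave alkenes, silyl ethers and the free alcohols intact.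

Step 15
Reactants: 25 diol
Product: 26 C7 ketone
Conditions: Dess–Martin periodinane (1.5 equiv), NaHCO3, CH2Cl2, 0 °C → rt
Reagents that add atoms: none
Why: Only the secondary C7 hydroxyl can be oxidised (the C10 hydroxyl is tertiary, the others are silylated), and the buffered periodinane conditions should not epimerise C6.

Step 16
Reactants: 26 ketone; 27 isopropenylmagnesium bromide
Product: 28 C7 tertiary allylic alcohol (either C7 epimer)
Conditions: 27 (4 equiv), anhydrous CeCl3 (4 equiv), THF, −78 → 0 °C
Reagents that add atoms: none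
Why: The organocerium reagent formed from the Grignard reagent and CeCl3 adds 1,2 to the hindered, enolisable ketone without deprotonating C6 (one equivalent is consumed by the C10 hydroxyl); the configuration of the new carbinol carbon is irrelevant because C7 becomes sp2 in the next step.

Step 17
Reactants: 28 tertiary allylic alcohol
Product: 29 bis(silyl) ether of the target enal
Conditions: pyridinium chlorochromate (C5H5NH)[CrO3Cl] (3 equiv), 4 Å MS, CH2Cl2, rt
Reagents that add atoms: pyridinium chlorochromate, [O-][Cr](=O)(=O)Cl.c1cc[nH+]cc1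
Why: Babler–Dauben oxidative transposition, in which the tertiary allylic chromate ester undergoes a [3,3] shift to the primary allylic chromate that is oxidised to the enal; in the chair-like shift the bulky chromate-bearing terminus should avoid the branched C6 and end syn to the ring CH2 (C8), which gives the formyl group cis to C8 and the methyl group cis to C6, while the tertiary C10 hydroxyl cannot be oxidised.

Step 18
Reactants: 29 bis(silyl) ether
Product: 30 target compound CNP0417035.1
Conditions: HF·pyridine, pyridine, THF, 0 °C → rt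
Reagents that add atoms: none
Why: Fluoride cleaves the primary and the secondary allylic silyl ether, and buffering with pyridine should protect the enal, the tertiary alcohol and the allylic alcohol from acid.

**Compound list**

1 | tert-butyl(but-3-yn-1-yloxy)dimethylsilane | C#CCCO[Si](C)(C)C(C)(C)C | starting material
2 | 2-bromopropene | C=C(C)Br | starting material
3 | chlorobis(cyclopentadienyl)[(E)-4-(tert-butyldimethylsilyloxy)but-1-enyl]zirconium | Cl[Zr](/C=C/CCO[Si](C)(C)C(C)(C)C)(C1C=CC=C1)C1C=CC=C1 | intermediate (not isolated)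
4 | (E)-tert-butyldimethyl[(5-methylhexa-3,5-dien-1-yl)oxy]silane | C=C(C)/C=C/CCO[Si](C)(C)C(C)(C)C | intermediate
5 | (Z)-tert-butyldimethyl{[5-methyl-6-(4,4,5,5-tetramethyl-1,3,2-dioxaborolan-2-yl)hex-4-en-1-yl]oxy}silane | CC1(C)OB(C/C(C)=C\CCCO[Si](C)(C)C(C)(C)C)OC1(C)C | intermediate
6 | pent-4-enal | C=CCCC=O | starting material
7 | pinacol borate ester of 8 | C=CCC[C@H](OB1OC(C)(C)C(C)(C)O1)[C@@H](CCCO[Si](C)(C)C(C)(C)C)C(C)=C | intermediate (not isolated)
8 | (3S,4S)-3-[3-(tert-butyldimethylsilyloxy)propyl]-2-methylocta-1,7-dien-4-ol | C=CCC[C@H](O)[C@@H](CCCO[Si](C)(C)C(C)(C)C)C(C)=C | intermediate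
9 | (5S,6S)-5-hydroxy-7-methyl-6-[3-(tert-butyldimethylsilyloxy)propyl]oct-7-en-2-one | CC(=O)CC[C@H](O)[C@@H](CCCO[Si](C)(C)C(C)(C)C)C(C)=C | intermediate
10 | 5-hydroxy-7-iodo-7-methyl-8-(phenylsulfonyl)-6-[3-(tert-butyldimethylsilyloxy)propyl]octan-2-one (C5 and C6 as in 9, both C7 epimers) | CC(=O)CC[C@H](O)[C@@H](CCCO[Si](C)(C)C(C)(C)C)C(C)(I)CS(=O)(=O)c1ccccc1 | intermediate (not isolated)
11 | (5S,6S,7E)-5-hydroxy-7-methyl-8-(phenylsulfonyl)-6-[3-(tert-butyldimethylsilyloxy)propyl]oct-7-en-2-one | CC(=O)CC[C@H](O)[C@@H](CCCO[Si](C)(C)C(C)(C)C)/C(C)=C/S(=O)(=O)c1ccccc1 | intermediate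
12 | (1S,2S,3S,4S)-1,2-dimethyl-2-[(phenylsulfonyl)methyl]-3-[3-(tert-butyldimethylsilyloxy)propyl]cyclohexane-1,4-diol | O=S(=O)(c1ccccc1)C[C@@]1(C)[C@H](CCCO[Si](C)(C)C(C)(C)C)[C@@H](O)CC[C@]1(C)O | intermediate
13 | geranyl bromide, (2E)-1-bromo-3,7-dimethylocta-2,6-diene | CC(C)=CCC/C(C)=C/CBr | starting material
14 | acetaldehyde N,N-dimethylhydrazone | C/C=N/N(C)C | starting material
15 | (4E)-5,9-dimethyldeca-4,8-dienal N,N-dimethylhydrazone | CC(C)=CCC/C(C)=C/CCC=NN(C)C | intermediate (not isolated)
16 | (4E)-5,9-dimethyldeca-4,8-dienal | CC(C)=CCC/C(C)=C/CCC=O | intermediate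
17 | ethyl 2-(triphenylphosphoranylidene)propanoate | CCOC(=O)C(C)=P(c1ccccc1)(c1ccccc1)c1ccccc1 | starting material
18 | (2R,4E)-5,9-dimethyl-2-(phenylaminooxy)deca-4,8-dienal | CC(C)=CCC/C(C)=C/C[C@@H](ONc1ccccc1)C=O | intermediate (not isolated)
19 | ethyl (2E,4R,6E)-2,7,11-trimethyl-4-(phenylaminooxy)dodeca-2,6,10-trienoate | CCOC(=O)/C(C)=C/[C@H](ONc1ccccc1)C/C=C(\C)CCC=C(C)C | intermediate
20 | ethyl (2E,4R,6E)-4-hydroxy-2,7,11-trimethyldodeca-2,6,10-trienoate | CCOC(=O)/C(C)=C/[C@H](O)C/C=C(\C)CCC=C(C)C | intermediate
21 | ethyl (2E,4R,6E)-4-(tert-butyldimethylsilyloxy)-2,7,11-trimethyldodeca-2,6,10-trienoate | CCOC(=O)/C(C)=C/[C@H](O[Si](C)(C)C(C)(C)C)C/C=C(\C)CCC=C(C)C | intermediate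
22 | (2E,4R,6E)-4-(tert-butyldimethylsilyloxy)-2,7,11-trimethyldodeca-2,6,10-trien-1-ol | OC/C(C)=C/[C@H](O[Si](C)(C)C(C)(C)C)C/C=C(\C)CCC=C(C)C | intermediate
23 | (2E,4R,6E)-1-bromo-4-(tert-butyldimethylsilyloxy)-2,7,11-trimethyldodeca-2,6,10-triene | BrC/C(C)=C/[C@H](O[Si](C)(C)C(C)(C)C)C/C=C(\C)CCC=C(C)C | intermediate
24 | alkylated sulfone: 12 carrying at C12 the (2E,4R,6E)-4-(tert-butyldimethylsilyloxy)-2,7,11-trimethyldodeca-2,6,10-trienyl group, both C12 epimers | CC(C)=CCC/C(C)=C/C[C@@H](O[Si](C)(C)C(C)(C)C)/C=C(\C)CC(S(=O)(=O)c1ccccc1)[C@@]1(C)[C@H](CCCO[Si](C)(C)C(C)(C)C)[C@@H](O)CC[C@]1(C)O | intermediate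
25 | desulfonylated diol (C7 and C10 hydroxyls free, C3 and C16 silylated) | CC(C)=CCC/C(C)=C/C[C@@H](O[Si](C)(C)C(C)(C)C)/C=C(\C)CC[C@@]1(C)[C@H](CCCO[Si](C)(C)C(C)(C)C)[C@@H](O)CC[C@]1(C)O | intermediate
26 | C7 ketone | CC(C)=CCC/C(C)=C/C[C@@H](O[Si](C)(C)C(C)(C)C)/C=C(\C)CC[C@@]1(C)[C@H](CCCO[Si](C)(C)C(C)(C)C)C(=O)CC[C@]1(C)O | intermediate
27 | isopropenylmagnesium bromide | C=C(C)[Mg]Br | starting material
28 | C7 isopropenyl carbinol (either C7 epimer) | CC(C)=CCC/C(C)=C/C[C@@H](O[Si](C)(C)C(C)(C)C)/C=C(\C)CC[C@@]1(C)[C@H](CCCO[Si](C)(C)C(C)(C)C)C(O)(C(C)=C)CC[C@]1(C)O | intermediate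
29 | 3,16-bis(tert-butyldimethylsilyl) ether of the target | CC(C)=CCC/C(C)=C/C[C@@H](O[Si](C)(C)C(C)(C)C)/C=C(\C)CC[C@@]1(C)[C@H](CCCO[Si](C)(C)C(C)(C)C)/C(=C(\C)C=O)CC[C@]1(C)O | intermediate
30 | CNP0417035.1, (6R,10S,11S,16R)-configured 3,10,16-trihydroxy iridal-type enal | CC(C)=CCC/C(C)=C/C[C@@H](O)/C=C(\C)CC[C@@]1(C)[C@H](CCCO)/C(=C(\C)C=O)CC[C@]1(C)O | target

**Step count and risks**

Total step count: 18. Longest linear sequence: 12 steps (steps 1–6, then 13–18; the side-chain branch 7–12, then 13–18, is equally long).

Most likely to fail: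

Step 6. Electron transfer to the vinyl sulfone (saturation or loss of benzenesulfinate) may outrun ketyl formation, or the two chair arrangements may not be discriminated well enough. The fallback sets out from 11 and comes back at 12, and closes the same C10–C11 bond as a radical conjugate addition started by metal-hydride hydrogen-atom transfer. Compound 11 would be treated with Et3SiOTf and Et3N to give the triethylsilyl enol ether that also carries a C7 triethylsilyl ether, F1 (either enol ether regioisomer serves, since both give the same radical). Fe(acac)3 and PhSiH3 in EtOH would deliver a hydrogen atom to the enol ether, and the α-silyloxy radical at C10 would close 6-exo onto C11 to give the cyclised bis(triethylsilyl) ether F2. PPTS in MeOH would remove both triethylsilyl groups and return 12.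

Step 17. The tertiary allylic chromate ester may ionise (transannular trapping by the C10 hydroxyl, elimination to dienes) faster than it rearranges, and the shift may not control the new alkene geometry fully. The fallback sets out from 28 and comes back at 29, and separates transposition from oxidation. Catalytic Ph3SiOReO3 in Et2O at low temperature would equilibrate 28 by a reversible [3,3] shift to the primary allylic alcohol with the tetrasubstituted C7=C2 alkene, F3, under neutral conditions. MnO2 in CH2Cl2 would then oxidise only this allylic primary alcohol to 29.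

Step 13. Within the trianion, O-alkylation or proton transfer may compete, and C-alkylation of the carbanion next to the quaternary centre may be slow. The fallback sets out from 12 and comes back at 25, and replaces the polyanion by a protected mono-anion. 1-(Trimethylsilyl)imidazole would convert 12 into its bis(trimethylsilyl) ether F4. One equivalent of n-BuLi in THF/DMPU would then form only the α-sulfonyl carbanion, which would be alkylated with 23 to the silylated coupled sulfone F5. Na(Hg)/Na2HPO4 in MeOH, followed by K2CO3 in MeOH, would remove the sulfonyl group and both trimethylsilyl groups and return 25.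

**Further compounds**

F1 | step 6 | (5S,6S,7E)-7-methyl-8-(phenylsulfonyl)-6-[3-(tert-butyldimethylsilyloxy)propyl]-2,5-bis(triethylsilyloxy)octa-1,7-diene | C=C(O[Si](CC)(CC)CC)CC[C@H](O[Si](CC)(CC)CC)[C@@H](CCCO[Si](C)(C)C(C)(C)C)/C(C)=C/S(=O)(=O)c1ccccc1
F2 | step 6 | 1,4-bis(triethylsilyl) ether of 12 | O=S(=O)(c1ccccc1)C[C@@]1(C)[C@H](CCCO[Si](C)(C)C(C)(C)C)[C@@H](O[Si](CC)(CC)CC)CC[C@]1(C)O[Si](CC)(CC)CC
F3 | step 17 | C1 primary allylic alcohol corresponding to 29 | CC(C)=CCC/C(C)=C/C[C@@H](O[Si](C)(C)C(C)(C)C)/C=C(\C)CC[C@@]1(C)[C@H](CCCO[Si](C)(C)C(C)(C)C)/C(=C(\C)CO)CC[C@]1(C)O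
F4 | step 13 | 1,4-bis(trimethylsilyl) ether of 12 | O=S(=O)(c1ccccc1)C[C@@]1(C)[C@H](CCCO[Si](C)(C)C(C)(C)C)[C@@H](O[Si](C)(C)C)CC[C@]1(C)O[Si](C)(C)C
F5 | step 13 | bis(trimethylsilyl) ether of 24 | CC(C)=CCC/C(C)=C/C[C@@H](O[Si](C)(C)C(C)(C)C)/C=C(\C)CC(S(=O)(=O)c1ccccc1)[C@@]1(C)[C@H](CCCO[Si](C)(C)C(C)(C)C)[C@@H](O[Si](C)(C)C)CC[C@]1(C)O[Si](C)(C)C
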